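Everything rests on disconnecting the dioxane ring at C2–C3. In the O1–C2(CO2H)–C3(aryl)–O4 unit of the 1,4-benzodioxane, C3 is a masked aroyl carbon and C2 the acidic α-carbon of an aryloxyacetate, so the precursor is a simple 4-bromocatechol carrying an aryl ester on the oxygen para to bromine and a CH2CO2Me arm on the other. One operation, intramolecular Claisen addition then cyclodehydration, closes the ring through C2–C3 and gives a flat 1,4-benzodioxine; a single carboxylate-directed asymmetric syn hydrogenation then sets both stereocentres cis. Heck coupling with a glycidate-derived (R)-lactate acrylate and acidolysis complete the synthesis.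

Key step: step 5

Remark: the target SMILES defines a cis-(2R,3R) dioxane ring (H2 and H3 on the same face) and an (R)-aryllactate; the route is built for this isomer, and the ligand antipode that gives (2R,3R) in step 7 is fixed in a first screen (both antipodes are available).

Step 1
Reactants: 1 3,4-dihydroxybenzoic acid
Product: 2 2,2-diphenyl-1,3-benzodioxole-5-carboxylic acid
Conditions: Ph2CCl2 (1.5 equiv), Ph2O, 175 °C; aq. work-up
Reagents that add atoms: dichlorodiphenylmethane, ClC(Cl)(c1ccccc1)c1ccccc1
Why: Ketalisation of the catechol with a gem-dichloride (diphenylmethylene ketal formation) masks both phenols with a group that resists base, hydrogen and palladium but falls to aqueous acid, and any acyl chloride formed at the carboxyl group is hydrolysed in the work-up.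

Step 2
Reactants: 3 (2-hydroxyphenoxy)acetic acid
Product: 4 methyl (2-hydroxyphenoxy)acetate
Conditions: MeOH, H2SO4 (cat.), reflux
Reagents that add atoms: methanol, CO
Why: Fischer esterification in excess methanol should give the methyl ester and reopen any 1,4-benzodioxan-2-one lactone, so the phenol stays free.

Step 3
Reactants: 4 methyl (2-hydroxyphenoxy)acetate
Product: 5 methyl (5-bromo-2-hydroxyphenoxy)acetate
Conditions: NBS (1.0 equiv), MeCN, −10 °C → rt
Reagents that add atoms: N-bromosuccinimide, O=C1CCC(=O)N1Br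
Why: Electrophilic aromatic bromination is directed para to the free hydroxyl, the stronger donor, which places bromine para to the oxygen that becomes O4.

Step 4
Reactants: 5 methyl (5-bromo-2-hydroxyphenoxy)acetate; 2 2,2-diphenyl-1,3-benzodioxole-5-carboxylic acid
Product: 6 methyl 2-{5-bromo-2-[(2,2-diphenyl-1,3-benzodioxole-5-carbonyl)oxy]phenoxy}acetate
Conditions: DCC (1.1 equiv), DMAP (0.1 equiv), CH2Cl2, 0 °C → rt
Reagents that add atoms: none
Why: Steglich esterification hangs the future C3 on the future O4 as an aryl ester, the phenol being acylated faster than it can lactonise onto its own methyl ester.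

Step 5
Reactants: 6 methyl 2-{5-bromo-2-[(2,2-diphenyl-1,3-benzodioxole-5-carbonyl)oxy]phenoxy}acetate
Product: 8 methyl 7-bromo-3-(2,2-diphenyl-1,3-benzodioxol-5-yl)-1,4-benzodioxine-2-carboxylate, via cyclic hemiketal 7 (not isolated)
Conditions: LiN(SiMe3)2 (2.2 equiv), THF, −78 → 0 °C; AcOH; solvent switch; TsOH·H2O (10 mol%), toluene, reflux, Dean–Stark
Reagents that add atoms: none
Why: The amide base removes a proton from the O1–CH2 group, the only enolisable position, and the ester enolate adds to the neighbouring aryl ester carbonyl (Baker–Venkataraman-type intramolecular Claisen reaction), which forms the C2–C3 bond and gives the cyclic tetrahedral adduct, i.e. the alkoxide of hemiketal 7 in ring–chain equilibrium with the β-keto ester phenoxide; the second equivalent of base stores it as the stabilised enolate and makes the closure irreversible. The closest known reaction type is the Dieckmann/Baker–Venkataraman acyl transfer followed by the acid cyclodehydration used for flavones, here with both ring oxygens already in place so that a 1,4-benzodioxine results. The six-membered ring closes in the 6-exo-trig mode (enolate carbon onto an exocyclic C=O), and the acid then ionises the hemiketal to an oxocarbenium ion at C3, stabilised by O4 and the dioxygenated aryl group, which loses the acidic H2. No stereocentre is carried on: the two centres of 7 are deliberately erased to give the planar C2=C3 enol ether on which step 7 acts. The step needs chemoselectivity only (ring closure instead of intermolecular acyl transfer, dehydration instead of lactonisation onto the methyl ester), secured by the six-membered transition state, the aryl ester as the only activated acyl donor and the irreversible loss of water under Dean–Stark conditions.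

Step 6
Reactants: 8 methyl 7-bromo-3-(2,2-diphenyl-1,3-benzodioxol-5-yl)-1,4-benzodioxine-2-carboxylate
Product: 9 7-bromo-3-(2,2-diphenyl-1,3-benzodioxol-5-yl)-1,4-benzodioxine-2-carboxylic acid
Conditions: LiOH·H2O (3 equiv), THF/MeOH/H2O, rt; then 1 M HCl, 0 °C
Reagents that add atoms: lithium hydroxide, [Li+].[OH-]
Why: Saponification by acyl–oxygen cleavage is done at the stage without stereocentres, where base cannot epimerise anything, and the vinylogous carbonate is a poor Michael acceptor while the ketal is base-stable.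

Step 7
Reactants: 9 7-bromo-3-(2,2-diphenyl-1,3-benzodioxol-5-yl)-1,4-benzodioxine-2-carboxylic acid
Product: 10 (2R,3R)-7-bromo-3-(2,2-diphenyl-1,3-benzodioxol-5-yl)-2,3-dihydro-1,4-benzodioxine-2-carboxylic acid
Conditions: H2 (30 bar), [Ir(cod)(L)]B[C6H3(CF3)2]4 (2 mol%, L = chiral spiro phosphine-oxazoline SIPHOX), Et3N (0.5 equiv), MeOH, 60 °C
Reagents that add atoms: none
Why: Carboxylate-directed iridium-catalysed asymmetric hydrogenation of an α-aryloxy α,β-unsaturated acid delivers both hydrogens to one face of the C2=C3 bond (syn addition), so H2 and H3 become cis, and the spiro ligand, in the antipode found to give (2R,3R), selects the face.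

Step 8
Reactants: 11 4-bromo-2-methoxyphenol
Product: 12 4-bromo-2-methoxy-1-(methoxymethoxy)benzene
Conditions: MOMCl (1.3 equiv), i-Pr2NEt (1.5 equiv), CH2Cl2, 0 °C → rt
Reagents that add atoms: chloromethyl methyl ether, COCCl
Why: O-Alkylation of the phenol installs a methoxymethyl ether that tolerates magnesium, acid chloride and palladium and is cleaved by the same acid as the ketal.

Step 9
Reactants: 12 4-bromo-2-methoxy-1-(methoxymethoxy)benzene; 13 methyl (2R)-oxirane-2-carboxylate
Product: 15 methyl (2R)-2-hydroxy-3-[3-methoxy-4-(methoxymethoxy)phenyl]propanoate, via aryl Grignard reagent 14 (not isolated)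
Conditions: Mg, THF, 40 °C; then CuI (10 mol%), 13 (0.8 equiv), −40 → −20 °C; aq. NH4Cl
Reagents that add atoms: none
Why: Copper-catalysed opening of the epoxide by the aryl Grignard reagent at the unsubstituted CH2 (SN2) leaves the bought stereocentre untouched, so the (R)-glycidate gives the (R)-aryllactate, and low temperature keeps the ester intact.

Step 10
Reactants: 15 methyl (2R)-2-hydroxy-3-[3-methoxy-4-(methoxymethoxy)phenyl]propanoate
Product: 16 4-methoxybenzyl (2R)-2-hydroxy-3-[3-methoxy-4-(methoxymethoxy)phenyl]propanoate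
Conditions: 4-methoxybenzyl alcohol (3 equiv), Ti(O-i-Pr)4 (15 mol%), toluene, 90 °C, MeOH distilled off
Reagents that add atoms: 4-methoxybenzyl alcohol, COc1ccc(CO)cc1
Why: Titanium-alkoxide-catalysed transesterification, neutral and chelation-assisted for α-hydroxy esters, exchanges the methyl ester for an acid-labile 4-methoxybenzyl ester without touching the stereocentre.

Step 11
Reactants: 16 4-methoxybenzyl (2R)-2-hydroxy-3-[3-methoxy-4-(methoxymethoxy)phenyl]propanoate; 17 acryloyl chloride
Product: 18 4-methoxybenzyl (2R)-3-[3-methoxy-4-(methoxymethoxy)phenyl]-2-(prop-2-enoyloxy)propanoate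
Conditions: Et3N (1.5 equiv), CH2Cl2, −20 → 0 °C, BHT (trace)
Reagents that add atoms: none
Why: O-Acylation of the secondary alcohol with the acid chloride gives the acrylate without involving the stereocentre.

Step 12
Reactants: 10 (2R,3R)-7-bromo-3-(2,2-diphenyl-1,3-benzodioxol-5-yl)-2,3-dihydro-1,4-benzodioxine-2-carboxylic acid; 18 4-methoxybenzyl (2R)-3-[3-methoxy-4-(methoxymethoxy)phenyl]-2-(prop-2-enoyloxy)propanoate
Product: 19 (2R,3R)-3-(2,2-diphenyl-1,3-benzodioxol-5-yl)-7-[(E)-3-{[(2R)-1-[(4-methoxybenzyl)oxy]-3-[3-methoxy-4-(methoxymethoxy)phenyl]-1-oxopropan-2-yl]oxy}-3-oxoprop-1-en-1-yl]-2,3-dihydro-1,4-benzodioxine-2-carboxylic acid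
Conditions: Pd2(dba)3 (2 mol%), [HP(t-Bu)3]BF4 (8 mol%), Cy2NMe (3 equiv), 1,4-dioxane, 60 °C
Reagents that add atoms: none
Why: Mizoroki–Heck reaction (oxidative addition of the aryl bromide to zerovalent palladium, syn insertion of the acrylate, syn β-hydride elimination) gives the (E)-cinnamate, while C2, carried as the non-enolisable ammonium carboxylate, and the lactate centre are not touched.

Step 13
Reactants: 19 (2R,3R)-3-(2,2-diphenyl-1,3-benzodioxol-5-yl)-7-[(E)-3-{[(2R)-1-[(4-methoxybenzyl)oxy]-3-[3-methoxy-4-(methoxymethoxy)phenyl]-1-oxopropan-2-yl]oxy}-3-oxoprop-1-en-1-yl]-2,3-dihydro-1,4-benzodioxine-2-carboxylic acid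
Product: 20 target
Conditions: TFA/CH2Cl2 (1:3), H2O (10 equiv), anisole (10 equiv), 0 °C → rt
Reagents that add atoms: none
Why: Acidolysis removes the diphenylmethylene ketal (hydrolysis to benzophenone), the methoxymethyl ether and the 4-methoxybenzyl ester (alkyl–oxygen cleavage, cation trapped by anisole) in one operation without base, which would epimerise C2 or open the dioxane ring through a quinone methide.

Compound list
1 | 3,4-dihydroxybenzoic acid | OC(=O)c1ccc(O)c(O)c1 | starting material
2 | 2,2-diphenyl-1,3-benzodioxole-5-carboxylic acid | OC(=O)c1ccc2OC(c3ccccc3)(c3ccccc3)Oc2c1 | intermediate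
3 | (2-hydroxyphenoxy)acetic acid | OC(=O)COc1ccccc1O | starting material
4 | methyl (2-hydroxyphenoxy)acetate | COC(=O)COc1ccccc1O | intermediate
5 | methyl (5-bromo-2-hydroxyphenoxy)acetate | COC(=O)COc1cc(Br)ccc1O | intermediate
6 | methyl 2-{5-bromo-2-[(2,2-diphenyl-1,3-benzodioxole-5-carbonyl)oxy]phenoxy}acetate | COC(=O)COc1cc(Br)ccc1OC(=O)c1ccc2OC(c3ccccc3)(c3ccccc3)Oc2c1 | intermediate
7 | methyl 7-bromo-3-(2,2-diphenyl-1,3-benzodioxol-5-yl)-3-hydroxy-2,3-dihydro-1,4-benzodioxine-2-carboxylate (cyclic hemiketal, stereoisomer mixture, not isolated) | COC(=O)C1Oc2cc(Br)ccc2OC1(O)c1ccc2OC(c3ccccc3)(c3ccccc3)Oc2c1 | intermediate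
8 | methyl 7-bromo-3-(2,2-diphenyl-1,3-benzodioxol-5-yl)-1,4-benzodioxine-2-carboxylate | COC(=O)C1=C(c2ccc3OC(c4ccccc4)(c4ccccc4)Oc3c2)Oc2ccc(Br)cc2O1 | intermediate
9 | 7-bromo-3-(2,2-diphenyl-1,3-benzodioxol-5-yl)-1,4-benzodioxine-2-carboxylic acid | OC(=O)C1=C(c2ccc3OC(c4ccccc4)(c4ccccc4)Oc3c2)Oc2ccc(Br)cc2O1 | intermediate
10 | (2R,3R)-7-bromo-3-(2,2-diphenyl-1,3-benzodioxol-5-yl)-2,3-dihydro-1,4-benzodioxine-2-carboxylic acid (cis) | Brc1ccc2c(c1)O[C@@H](C(=O)O)[C@@H](c1ccc3OC(c4ccccc4)(c4ccccc4)Oc3c1)O2 | intermediate
11 | 4-bromo-2-methoxyphenol | COc1cc(Br)ccc1O | starting material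
12 | 4-bromo-2-methoxy-1-(methoxymethoxy)benzene | COCOc1ccc(Br)cc1OC | intermediate
13 | methyl (2R)-oxirane-2-carboxylate (methyl (R)-glycidate) | COC(=O)[C@H]1CO1 | starting material
14 | [3-methoxy-4-(methoxymethoxy)phenyl]magnesium bromide (not isolated) | COCOc1ccc([Mg]Br)cc1OC | intermediate
15 | methyl (2R)-2-hydroxy-3-[3-methoxy-4-(methoxymethoxy)phenyl]propanoate | COCOc1ccc(C[C@@H](O)C(=O)OC)cc1OC | intermediate
16 | 4-methoxybenzyl (2R)-2-hydroxy-3-[3-methoxy-4-(methoxymethoxy)phenyl]propanoate | COCOc1ccc(C[C@@H](O)C(=O)OCc2ccc(OC)cc2)cc1OC | intermediate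
17 | acryloyl chloride | C=CC(=O)Cl | starting material
18 | 4-methoxybenzyl (2R)-3-[3-methoxy-4-(methoxymethoxy)phenyl]-2-(prop-2-enoyloxy)propanoate | COCOc1ccc(C[C@@H](OC(=O)C=C)C(=O)OCc2ccc(OC)cc2)cc1OC | intermediate
19 | (2R,3R)-3-(2,2-diphenyl-1,3-benzodioxol-5-yl)-7-[(E)-3-{[(2R)-1-[(4-methoxybenzyl)oxy]-3-[3-methoxy-4-(methoxymethoxy)phenyl]-1-oxopropan-2-yl]oxy}-3-oxoprop-1-en-1-yl]-2,3-dihydro-1,4-benzodioxine-2-carboxylic acid | COc1cc(C[C@@H](OC(=O)/C=C/c2ccc3c(c2)O[C@@H](C(=O)O)[C@@H](c2ccc4OC(c5ccccc5)(c5ccccc5)Oc4c2)O3)C(=O)OCc2ccc(OC)cc2)ccc1OCOC | intermediate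
20 | target | COc1cc(C[C@@H](OC(=O)/C=C/c2ccc3c(c2)O[C@@H](C(=O)O)[C@@H](c2ccc(O)c(O)c2)O3)C(=O)O)ccc1O | target

Total step count: 13. Longest linear sequence: 8 steps (steps 2, 3, 4, 5, 6, 7, 12, 13, starting from 3).

Steps most likely to fail

Step 7. Hydrogen uptake at the fully substituted, donor-flanked C2=C3 bond may be slow, the face discrimination may be poor, or hydrodebromination may compete. The fallback sets out from 9 and comes back at 10. It keeps the syn hydrogenation for the cis relationship but takes the absolute configuration from a classical resolution instead of a chiral catalyst. Hydrogenation of 9 with the achiral cationic complex [Ir(cod)(PCy3)(py)]PF6 (H2, CH2Cl2), which reduces tetrasubstituted alkenes under carboxyl direction, should give the racemic cis-7-bromo-3-(2,2-diphenyl-1,3-benzodioxol-5-yl)-2,3-dihydro-1,4-benzodioxine-2-carboxylic acid F1. Fractional crystallisation with 1-phenylethylamine (whichever enantiomer gives the less soluble salt of the wanted acid) should give the 1-phenylethylammonium salt of the (2R,3R) acid F2, and acidification releases 10.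

Step 5. The enolate or the liberated phenoxide may transfer the acyl group between molecules instead of closing the ring, and in the acid stage lactonisation onto the methyl ester or partial loss of the ketal may compete with dehydration. The fallback sets out from 6 and comes back at 8. It closes the ring through the same C2–C3 bond by an intramolecular Wittig olefination of the aryl ester carbonyl, with no acid stage. Radical bromination of the O–CH2 group of 6 (NBS, AIBN cat., PhCF3, 80 °C) should give methyl 2-bromo-2-{5-bromo-2-[(2,2-diphenyl-1,3-benzodioxole-5-carbonyl)oxy]phenoxy}acetate F3. Displacement with PPh3 in toluene should give the corresponding triphenylphosphonium bromide F4. With Et3N in toluene at reflux, the ester-stabilised α-aryloxy ylide should attack the neighbouring aryl ester carbonyl in a six-membered ring and expel triphenylphosphine oxide to give 8.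

Step 13. Once the electron-rich free catechol is unmasked, acid may ionise the C3–O4 benzylic ether and erode the cis configuration, and the three liberated cations may alkylate the product rings. The fallback sets out from 10 and comes back at 20. It exchanges the ketal for acetates before the coupling, so that the last acid treatment meets an electron-poor aryl group at C3 and the catechol is released under neutral conditions.
- Brief TFA/CH2Cl2/H2O treatment of 10, where only one cation is released and any trans isomer can still be removed by crystallisation, should give (2R,3R)-7-bromo-3-(3,4-dihydroxyphenyl)-2,3-dihydro-1,4-benzodioxine-2-carboxylic acid F5.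
- Acid-catalysed acetylation (Ac2O, H2SO4 cat., then water) should give the 3,4-diacetoxyphenyl analogue F6.
- Heck coupling of F6 with 18 under the conditions of step 12 should give the diacetate of the coupled product, still carrying the methoxymethyl ether and the 4-methoxybenzyl ester, F7.
- TFA/anisole/H2O should remove these two groups and give the diacetate of the target, F8.
- Ammonium acetate in aqueous methanol at rt, which cleaves aryl acetates selectively, should give 20.

Further compounds
F1 | step 7 | racemic cis-7-bromo-3-(2,2-diphenyl-1,3-benzodioxol-5-yl)-2,3-dihydro-1,4-benzodioxine-2-carboxylic acid (both enantiomers) | Brc1ccc2c(c1)O[C@@H](C(=O)O)[C@@H](c1ccc3OC(c4ccccc4)(c4ccccc4)Oc3c1)O2.Brc1ccc2c(c1)O[C@H](C(=O)O)[C@H](c1ccc3OC(c4ccccc4)(c4ccccc4)Oc3c1)O2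
F2 | step 7 | 1-phenylethylammonium (2R,3R)-7-bromo-3-(2,2-diphenyl-1,3-benzodioxol-5-yl)-2,3-dihydro-1,4-benzodioxine-2-carboxylate (one enantiomer of the amine, drawn without its configuration) | Brc1ccc2c(c1)O[C@@H](C(=O)[O-])[C@@H](c1ccc3OC(c4ccccc4)(c4ccccc4)Oc3c1)O2.CC([NH3+])c1ccccc1
F3 | step 5 | methyl 2-bromo-2-{5-bromo-2-[(2,2-diphenyl-1,3-benzodioxole-5-carbonyl)oxy]phenoxy}acetate | COC(=O)C(Br)Oc1cc(Br)ccc1OC(=O)c1ccc2OC(c3ccccc3)(c3ccccc3)Oc2c1
F4 | step 5 | (1-{5-bromo-2-[(2,2-diphenyl-1,3-benzodioxole-5-carbonyl)oxy]phenoxy}-2-methoxy-2-oxoethyl)triphenylphosphonium bromide | COC(=O)C(Oc1cc(Br)ccc1OC(=O)c1ccc2OC(c3ccccc3)(c3ccccc3)Oc2c1)[P+](c1ccccc1)(c1ccccc1)c1ccccc1.[Br-]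
F5 | step 13 | (2R,3R)-7-bromo-3-(3,4-dihydroxyphenyl)-2,3-dihydro-1,4-benzodioxine-2-carboxylic acid | Brc1ccc2c(c1)O[C@@H](C(=O)O)[C@@H](c1ccc(O)c(O)c1)O2
F6 | step 13 | (2R,3R)-7-bromo-3-(3,4-diacetoxyphenyl)-2,3-dihydro-1,4-benzodioxine-2-carboxylic acid | Brc1ccc2c(c1)O[C@@H](C(=O)O)[C@@H](c1ccc(OC(C)=O)c(OC(C)=O)c1)O2
F7 | step 13 | (2R,3R)-3-(3,4-diacetoxyphenyl)-7-[(E)-3-{[(2R)-1-[(4-methoxybenzyl)oxy]-3-[3-methoxy-4-(methoxymethoxy)phenyl]-1-oxopropan-2-yl]oxy}-3-oxoprop-1-en-1-yl]-2,3-dihydro-1,4-benzodioxine-2-carboxylic acid | COc1cc(C[C@@H](OC(=O)/C=C/c2ccc3c(c2)O[C@@H](C(=O)O)[C@@H](c2ccc(OC(C)=O)c(OC(C)=O)c2)O3)C(=O)OCc2ccc(OC)cc2)ccc1OCOC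
F8 | step 13 | 3,4-di-O-acetate of the target (acetates on the catechol ring at C3) | COc1cc(C[C@@H](OC(=O)/C=C/c2ccc3c(c2)O[C@@H](C(=O)O)[C@@H](c2ccc(OC(C)=O)c(OC(C)=O)c2)O3)C(=O)O)ccc1O
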